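**Retrosynthetic overview**
1. Target ⇐ C10–O desilylation ⇐ reagent-controlled (CBS) reduction of the C3 enone ⇐ ten-membered ring closed last by intramolecular Nozaki–Hiyama–Kishi coupling (C3–C4) of a (Z)-alkenyl iodide onto a C3 aldehyde.
2. cis-α-Methylene-γ-lactone ⇐ key fragment union: intermolecular indium Barbier allylation (C6–C7) of (Z)-3-iodobut-2-enal with a (Z)-2-(bromomethyl)enoate, then lactonisation on O6.
3. Bromide ⇐ Morita–Baylis–Hillman reaction and SN2′ bromination of an α-PMB-oxy aldehyde ⇐ epoxygeraniol (Sharpless, sets C10), 1,3-dithiane (brings C7), Zn(BH4)2 reduction (sets C8).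
4. The angelate goes on C8–OH right after lactone formation; the prenyl alkene of geraniol is the masked C3 aldehyde.
5. Ring order: γ-lactone first (step 15), cyclodecene second (step 19).

Assumption: C-numbers in the comments use germacranolide numbering of the target (C12 lactone carbonyl, C13 exocyclic CH2, C14 methyl on C10, C15 methyl on C4); CIP descriptors in names are those of each compound itself.

**Route**

Step 1
Reactants: 1 geraniol
Product: 2 [(2S,3S)-3-methyl-3-(4-methylpent-3-en-1-yl)oxiran-2-yl]methanol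
Conditions: Ti(OiPr)4 (5 mol %), L-(+)-diethyl tartrate (7 mol %), tBuOOH, 4 Å MS, CH2Cl2, −20 °C
Reagents that add atoms: tert-butyl hydroperoxide, CC(C)(C)OO
Why: Sharpless asymmetric epoxidation touches only the allylic alkene and, with L-(+)-tartrate, gives the (2S,3S)-epoxide whose C3–O bond becomes the (10S) tertiary carbinol.

Step 2
Reactants: 2 epoxygeraniol
Product: 3 (2R,3S)-3-methyl-3-(4-methylpent-3-en-1-yl)oxirane-2-carbaldehyde
Conditions: Dess–Martin periodinane, pyridine, CH2Cl2, 0 °C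
Reagents that add atoms: none
Why: Dess–Martin oxidation of the primary alcohol is neutral and leaves the epoxide and its stereocentres untouched.

Step 3
Reactants: 3 epoxy aldehyde; 4 1,3-dithiane
Product: 6 (1,3-dithian-2-yl)[(2S,3S)-3-methyl-3-(4-methylpent-3-en-1-yl)oxiran-2-yl]methanol as both carbinol epimers, via 2-lithio-1,3-dithiane 5 (not isolated)
Conditions: 4, n-BuLi, THF, −30 °C; then 3, −78 °C; H2O
Reagents that add atoms: none
Why: Corey–Seebach acyl-anion addition to the aldehyde is much faster than epoxide opening at −78 °C and brings in C7 at the aldehyde oxidation level; the carbinol configuration is irrelevant because it is oxidised next.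

Step 4
Reactants: 6 carbinol mixture
Product: 7 (1,3-dithian-2-yl)[(2R,3S)-3-methyl-3-(4-methylpent-3-en-1-yl)oxiran-2-yl]methanone
Conditions: (COCl)2, DMSO, CH2Cl2, −78 °C; Et3N, to −20 °C
Reagents that add atoms: none
Why: Swern oxidation tolerates the dithiane sulfur atoms and the epoxide and converges both epimers to one α,β-epoxy ketone.

Step 5
Reactants: 7 epoxy ketone
Product: 8 (R)-(1,3-dithian-2-yl)[(2S,3S)-3-methyl-3-(4-methylpent-3-en-1-yl)oxiran-2-yl]methanol
Conditions: Zn(BH4)2, Et2O, −30 °C; aq. NH4Cl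
Reagents that add atoms: none
Why: Chelation-controlled reduction (zinc bridges the carbonyl and epoxide oxygens, hydride enters anti to the epoxide C–C bond) gives the anti epoxy alcohol, which is the (8R) carbinol with the 8,10-anti pattern of the target.

Step 6
Reactants: 8 epoxy alcohol
Product: 9 2-{(R)-[(4-methoxybenzyl)oxy][(2S,3S)-3-methyl-3-(4-methylpent-3-en-1-yl)oxiran-2-yl]methyl}-1,3-dithiane
Conditions: NaH, 4-methoxybenzyl bromide, nBu4NI (cat.), THF/DMF, 0 °C to rt
Reagents that add atoms: 4-methoxybenzyl bromide, COc1ccc(CBr)cc1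
Why: Williamson etherification of the only free hydroxyl under aprotic conditions installs the small, DDQ-cleavable PMB group on O8 without touching the stereocentre.

Step 7
Reactants: 9 PMB ether
Product: 10 (1R,3S)-1-(1,3-dithian-2-yl)-1-[(4-methoxybenzyl)oxy]-3,7-dimethyloct-6-en-3-ol
Conditions: LiBHEt3, THF, 0 °C to rt; H2O
Reagents that add atoms: none
Why: SN2 hydride opening of the trisubstituted epoxide occurs at the less substituted carbon (C9), so the C10–O bond and its Sharpless-derived configuration are retained in the tertiary alcohol.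

Step 8
Reactants: 10 tertiary alcohol
Product: 11 triethyl{[(1R,3S)-1-(1,3-dithian-2-yl)-1-[(4-methoxybenzyl)oxy]-3,7-dimethyloct-6-en-3-yl]oxy}silane
Conditions: Et3SiOTf, 2,6-lutidine, CH2Cl2, −78 to 0 °C
Reagents that add atoms: triethylsilyl trifluoromethanesulfonate, CC[Si](CC)(CC)OS(=O)(=O)C(F)(F)F
Why: Silyl triflate silylation caps the hindered tertiary O10 so that it cannot later form a lactol or hemiketal with C3.

Step 9
Reactants: 11 dithiane
Product: 12 (2R,4S)-2-[(4-methoxybenzyl)oxy]-4,8-dimethyl-4-[(triethylsilyl)oxy]non-7-enal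
Conditions: MeI, CaCO3, MeCN/H2O 9:1, 45 °C
Reagents that add atoms: water, O
Why: Alkylative hydrolysis of the dithioacetal under buffered neutral conditions releases the α-alkoxy aldehyde without epimerising C8 or cleaving the silyl or PMB ether.

Step 10
Reactants: 12 aldehyde; 13 methyl acrylate
Product: 14 methyl (4R,6S)-3-hydroxy-4-[(4-methoxybenzyl)oxy]-6,10-dimethyl-2-methylidene-6-[(triethylsilyl)oxy]undec-9-enoate as both C3 epimers
Conditions: 13 (10 equiv, neat), DABCO (1 equiv), MeOH (3 equiv), rt, 5 d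
Reagents that add atoms: none
Why: The Morita–Baylis–Hillman reaction works on inductively activated α-alkoxy aldehydes and builds C11–C13 of the acrylate; the new carbinol centre is erased in the next step.

Step 11
Reactants: 14 Morita–Baylis–Hillman adduct
Product: 15 methyl (2Z,4R,6S)-2-(bromomethyl)-4-[(4-methoxybenzyl)oxy]-6,10-dimethyl-6-[(triethylsilyl)oxy]undeca-2,9-dienoate
Conditions: NBS, Me2S (premixed, CH2Cl2, 0 °C); then 14, 0 °C to rt
Reagents that add atoms: N-bromosuccinimide, O=C1CCC(=O)N1Br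
Why: Corey–Kim activation followed by SN2′ bromide attack gives the rearranged primary allylic bromide with the chain trans to the ester (Z); premixing leaves no free NBS to attack the prenyl alkene or the anisyl ring.

Step 12
Reactants: 16 ethyl but-2-ynoate
Product: 17 ethyl (2Z)-3-iodobut-2-enoate
Conditions: NaI, AcOH, 115 °C
Reagents that add atoms: sodium iodide, [Na+].[I-]
Why: Conjugate hydroiodination of the ynoate proceeds by anti addition and gives the Z-β-iodo enoate, which fixes the ring alkene geometry of the target.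

Step 13
Reactants: 17 iodo ester
Product: 18 (2Z)-3-iodobut-2-en-1-ol
Conditions: iBu2AlH (2.2 equiv), CH2Cl2, −78 °C; aq. potassium sodium tartrate
Reagents that add atoms: none
Why: Aluminium hydride 1,2-reduction of the ester leaves the alkenyl iodide and its geometry intact.

Step 14
Reactants: 18 allylic alcohol
Product: 19 (2Z)-3-iodobut-2-enal
Conditions: MnO2 (15 equiv), CH2Cl2, rt, dark; used at once
Reagents that add atoms: none
Why: Allylic oxidation on MnO2 is neutral and fast enough to avoid Z to E isomerisation of the sensitive enal.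

Step 15
Reactants: 15 allylic bromide; 19 aldehyde
Product: 22 (4R,5R)-5-[(1Z)-2-iodoprop-1-en-1-yl]-4-{(1R,3S)-1-[(4-methoxybenzyl)oxy]-3,7-dimethyl-3-[(triethylsilyl)oxy]oct-6-en-1-yl}-3-methylideneoxolan-2-one, via allylindium dibromide 20 (not isolated), via hydroxy ester 21 (not isolated)
Conditions: indium powder, THF/H2O 3:1, rt; then PPTS (cat.), PhMe, 50 °C
Reagents that add atoms: none
Why: Barbier carbonyl allylation through a closed chair transition state: the Z-allylindium holds C8 axial so C6–C7 forms syn (cis-lactone), and with H-8 in the allyl plane (A(1,3) strain) the aldehyde is expected to add anti to the bulky C9 branch on the face carrying the small OPMB group, giving the C6/C7 configuration of the target; PPTS then closes the lactone on O6 because O8 and O10 are blocked.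

Step 16
Reactants: 22 PMB ether
Product: 23 (4R,5R)-4-{(1R,3S)-1-hydroxy-3,7-dimethyl-3-[(triethylsilyl)oxy]oct-6-en-1-yl}-5-[(1Z)-2-iodoprop-1-en-1-yl]-3-methylideneoxolan-2-one
Conditions: DDQ (1.5 equiv), CH2Cl2/pH 7 buffer 10:1, 0 °C
Reagents that add atoms: none
Why: Oxidative PMB cleavage frees only O8 under buffered conditions that spare the tertiary silyl ether, the alkenyl iodide and the methylene lactone.

Step 17
Reactants: 23 alcohol; 24 angelic acid
Product: 26 (1R,3S)-1-[(2R,3R)-2-[(1Z)-2-iodoprop-1-en-1-yl]-4-methylidene-5-oxooxolan-3-yl]-3,7-dimethyl-3-[(triethylsilyl)oxy]oct-6-en-1-yl (2Z)-2-methylbut-2-enoate, via angelic 2,4,6-trichlorobenzoic anhydride 25 (not isolated)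
Conditions: 24, 2,4,6-Cl3C6H2COCl, Et3N, PhMe, rt, 2 h; then 23, 75 °C
Reagents that add atoms: none
Why: Yamaguchi mixed-anhydride esterification without DMAP or alkoxide acylates the hindered C8–OH with retention and avoids both angelate-to-tiglate isomerisation and 6,12 to 8,12 lactone migration.

Step 18
Reactants: 26 angelate
Product: 28 (1R,3S)-1-[(2R,3R)-2-[(1Z)-2-iodoprop-1-en-1-yl]-4-methylidene-5-oxooxolan-3-yl]-3-methyl-6-oxo-3-[(triethylsilyl)oxy]hexyl (2Z)-2-methylbut-2-enoate, via diol 27 (not isolated)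
Conditions: OsO4 (2 mol %), NMO (1.1 equiv), acetone/H2O, 0 °C; then NaIO4, rt
Reagents that add atoms: 4-methylmorpholine N-oxide, C[N+]1([O-])CCOCC1; water, O
Why: Electrophilic dihydroxylation picks the electron-rich trisubstituted prenyl alkene over the acrylate, angelate and iodoalkene, and periodate glycol cleavage then unmasks the C3 aldehyde.

Step 19
Reactants: 28 iodo aldehyde
Product: 30 (3aR,4R,6S,10Z,11aS)-9-hydroxy-6,10-dimethyl-3-methylidene-2-oxo-6-[(triethylsilyl)oxy]-2,3,3a,4,5,6,7,8,9,11a-decahydrocyclodeca[b]furan-4-yl (2Z)-2-methylbut-2-enoate as both C9 epimers, via alkenylchromium dichloride 29 (not isolated)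
Conditions: CrCl2 (10 equiv), NiCl2 (2 mol %), DMSO, 0.003 M, rt
Reagents that add atoms: none
Why: Intramolecular Nozaki–Hiyama–Kishi coupling adds the alkenylchromium chemoselectively to the aldehyde with retention of the Z geometry, the cis alkene and cis-fused lactone bringing the ends together; the C3 configuration is not relied on.

Step 20
Reactants: 30 allylic alcohol mixture
Product: 31 (3aR,4R,6S,10Z,11aS)-6,10-dimethyl-3-methylidene-2,9-dioxo-6-[(triethylsilyl)oxy]-2,3,3a,4,5,6,7,8,9,11a-decahydrocyclodeca[b]furan-4-yl (2Z)-2-methylbut-2-enoate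
Conditions: Dess–Martin periodinane, pyridine, CH2Cl2, 0 °C
Reagents that add atoms: none
Why: Dess–Martin oxidation converges both C3 epimers to one enone while the silyl ether on O10 prevents transannular hemiketal formation.

Step 21
Reactants: 31 enone
Product: 32 (3aR,4R,6S,9S,10Z,11aS)-9-hydroxy-6,10-dimethyl-3-methylidene-2-oxo-6-[(triethylsilyl)oxy]-2,3,3a,4,5,6,7,8,9,11a-decahydrocyclodeca[b]furan-4-yl (2Z)-2-methylbut-2-enoate
Conditions: (R)-2-methyl-CBS-oxazaborolidine (0.5 equiv), catecholborane, PhMe, −78 °C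
Reagents that add atoms: none
Why: Corey–Bakshi–Shibata reduction with the alkenyl branch as the large group and the (R)-catalyst delivers hydride to give the (3S) allylic alcohol under reagent control, and catecholborane at −78 °C leaves the lactone and angelate alone.

Step 22
Reactants: 32 silyl ether
Product: 33 (3aR,4R,6S,9S,10Z,11aS)-6,9-dihydroxy-6,10-dimethyl-3-methylidene-2-oxo-2,3,3a,4,5,6,7,8,9,11a-decahydrocyclodeca[b]furan-4-yl (2Z)-2-methylbut-2-enoate
Conditions: HF·pyridine, pyridine, THF, 0 °C to rt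
Reagents that add atoms: none
Why: Buffered fluoride desilylation frees the tertiary C10–OH without touching the α-methylene lactone, the angelate or the allylic alcohol, giving the target.

**Compound list**
1 | geraniol, (2E)-3,7-dimethylocta-2,6-dien-1-ol | CC(C)=CCC/C(C)=C/CO | starting material
2 | [(2S,3S)-3-methyl-3-(4-methylpent-3-en-1-yl)oxiran-2-yl]methanol | CC(C)=CCC[C@]1(C)O[C@H]1CO | intermediate
3 | (2R,3S)-3-methyl-3-(4-methylpent-3-en-1-yl)oxirane-2-carbaldehyde | CC(C)=CCC[C@]1(C)O[C@H]1C=O | intermediate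
4 | 1,3-dithiane | C1CSCSC1 | starting material
5 | 2-lithio-1,3-dithiane | [Li]C1SCCCS1 | intermediate (not isolated)
6 | (1,3-dithian-2-yl)[(2S,3S)-3-methyl-3-(4-methylpent-3-en-1-yl)oxiran-2-yl]methanol, both carbinol epimers | CC(C)=CCC[C@]1(C)O[C@H]1C(O)C1SCCCS1 | intermediate
7 | (1,3-dithian-2-yl)[(2R,3S)-3-methyl-3-(4-methylpent-3-en-1-yl)oxiran-2-yl]methanone | CC(C)=CCC[C@]1(C)O[C@H]1C(=O)C1SCCCS1 | intermediate
8 | (R)-(1,3-dithian-2-yl)[(2S,3S)-3-methyl-3-(4-methylpent-3-en-1-yl)oxiran-2-yl]methanol | CC(C)=CCC[C@]1(C)O[C@H]1[C@@H](O)C1SCCCS1 | intermediate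
9 | 2-{(R)-[(4-methoxybenzyl)oxy][(2S,3S)-3-methyl-3-(4-methylpent-3-en-1-yl)oxiran-2-yl]methyl}-1,3-dithiane | CC(C)=CCC[C@]1(C)O[C@H]1[C@@H](OCc1ccc(OC)cc1)C1SCCCS1 | intermediate
10 | (1R,3S)-1-(1,3-dithian-2-yl)-1-[(4-methoxybenzyl)oxy]-3,7-dimethyloct-6-en-3-ol | CC(C)=CCC[C@](C)(O)C[C@@H](OCc1ccc(OC)cc1)C1SCCCS1 | intermediate
11 | triethyl{[(1R,3S)-1-(1,3-dithian-2-yl)-1-[(4-methoxybenzyl)oxy]-3,7-dimethyloct-6-en-3-yl]oxy}silane | CC(C)=CCC[C@](C)(O[Si](CC)(CC)CC)C[C@@H](OCc1ccc(OC)cc1)C1SCCCS1 | intermediate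
12 | (2R,4S)-2-[(4-methoxybenzyl)oxy]-4,8-dimethyl-4-[(triethylsilyl)oxy]non-7-enal | CC(C)=CCC[C@](C)(O[Si](CC)(CC)CC)C[C@@H](OCc1ccc(OC)cc1)C=O | intermediate
13 | methyl acrylate | C=CC(=O)OC | starting material
14 | methyl (4R,6S)-3-hydroxy-4-[(4-methoxybenzyl)oxy]-6,10-dimethyl-2-methylidene-6-[(triethylsilyl)oxy]undec-9-enoate, both C3 epimers | CC(C)=CCC[C@](C)(O[Si](CC)(CC)CC)C[C@@H](OCc1ccc(OC)cc1)C(O)C(=C)C(=O)OC | intermediate
15 | methyl (2Z,4R,6S)-2-(bromomethyl)-4-[(4-methoxybenzyl)oxy]-6,10-dimethyl-6-[(triethylsilyl)oxy]undeca-2,9-dienoate | CC(C)=CCC[C@](C)(O[Si](CC)(CC)CC)C[C@@H](OCc1ccc(OC)cc1)/C=C(\CBr)C(=O)OC | intermediate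
16 | ethyl but-2-ynoate | CC#CC(=O)OCC | starting material
17 | ethyl (2Z)-3-iodobut-2-enoate | CCOC(=O)/C=C(/C)I | intermediate
18 | (2Z)-3-iodobut-2-en-1-ol | OC/C=C(/C)I | intermediate
19 | (2Z)-3-iodobut-2-enal | O=C/C=C(/C)I | intermediate
20 | allylindium dibromide from 15 (CH2InBr2 in place of CH2Br, same Z geometry) | CC(C)=CCC[C@](C)(O[Si](CC)(CC)CC)C[C@@H](OCc1ccc(OC)cc1)/C=C(\C[In](Br)Br)C(=O)OC | intermediate (not isolated)
21 | methyl (3S,4R,6S)-3-[(1R,2Z)-1-hydroxy-3-iodobut-2-en-1-yl]-4-[(4-methoxybenzyl)oxy]-6,10-dimethyl-2-methylidene-6-[(triethylsilyl)oxy]undec-9-enoate | COC(=O)C(=C)[C@@H]([C@@H](O)/C=C(/C)I)[C@H](OCc1ccc(OC)cc1)C[C@@](C)(O[Si](CC)(CC)CC)CCC=C(C)C | intermediate (not isolated)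
22 | (4R,5R)-5-[(1Z)-2-iodoprop-1-en-1-yl]-4-{(1R,3S)-1-[(4-methoxybenzyl)oxy]-3,7-dimethyl-3-[(triethylsilyl)oxy]oct-6-en-1-yl}-3-methylideneoxolan-2-one | C=C1C(=O)O[C@@H](/C=C(/C)I)[C@H]1[C@H](OCc2ccc(OC)cc2)C[C@@](C)(O[Si](CC)(CC)CC)CCC=C(C)C | intermediate
23 | (4R,5R)-4-{(1R,3S)-1-hydroxy-3,7-dimethyl-3-[(triethylsilyl)oxy]oct-6-en-1-yl}-5-[(1Z)-2-iodoprop-1-en-1-yl]-3-methylideneoxolan-2-one | C=C1C(=O)O[C@@H](/C=C(/C)I)[C@H]1[C@H](O)C[C@@](C)(O[Si](CC)(CC)CC)CCC=C(C)C | intermediate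
24 | angelic acid, (2Z)-2-methylbut-2-enoic acid | C/C=C(/C)C(=O)O | starting material
25 | angelic 2,4,6-trichlorobenzoic anhydride | C/C=C(/C)C(=O)OC(=O)c1c(Cl)cc(Cl)cc1Cl | intermediate (not isolated)
26 | (1R,3S)-1-[(2R,3R)-2-[(1Z)-2-iodoprop-1-en-1-yl]-4-methylidene-5-oxooxolan-3-yl]-3,7-dimethyl-3-[(triethylsilyl)oxy]oct-6-en-1-yl (2Z)-2-methylbut-2-enoate | C=C1C(=O)O[C@@H](/C=C(/C)I)[C@H]1[C@H](OC(=O)/C(C)=C\C)C[C@@](C)(O[Si](CC)(CC)CC)CCC=C(C)C | intermediate
27 | 6,7-diol of 26 (6,7-dihydroxy-3,7-dimethyloctyl chain, both C6 epimers) | C=C1C(=O)O[C@@H](/C=C(/C)I)[C@H]1[C@H](OC(=O)/C(C)=C\C)C[C@@](C)(O[Si](CC)(CC)CC)CCC(O)C(C)(C)O | intermediate (not isolated)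
28 | (1R,3S)-1-[(2R,3R)-2-[(1Z)-2-iodoprop-1-en-1-yl]-4-methylidene-5-oxooxolan-3-yl]-3-methyl-6-oxo-3-[(triethylsilyl)oxy]hexyl (2Z)-2-methylbut-2-enoate | C=C1C(=O)O[C@@H](/C=C(/C)I)[C@H]1[C@H](OC(=O)/C(C)=C\C)C[C@@](C)(O[Si](CC)(CC)CC)CCC=O | intermediate
29 | alkenylchromium dichloride from 28 (CrCl2 in place of I, same Z geometry) | C=C1C(=O)O[C@@H](/C=C(/C)[Cr](Cl)Cl)[C@H]1[C@H](OC(=O)/C(C)=C\C)C[C@@](C)(O[Si](CC)(CC)CC)CCC=O | intermediate (not isolated)
30 | (3aR,4R,6S,10Z,11aS)-9-hydroxy-6,10-dimethyl-3-methylidene-2-oxo-6-[(triethylsilyl)oxy]-2,3,3a,4,5,6,7,8,9,11a-decahydrocyclodeca[b]furan-4-yl (2Z)-2-methylbut-2-enoate, both C9 epimers | C=C1C(=O)O[C@H]2/C=C(/C)C(O)CC[C@](C)(O[Si](CC)(CC)CC)C[C@@H](OC(=O)/C(C)=C\C)[C@@H]12 | intermediate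
31 | (3aR,4R,6S,10Z,11aS)-6,10-dimethyl-3-methylidene-2,9-dioxo-6-[(triethylsilyl)oxy]-2,3,3a,4,5,6,7,8,9,11a-decahydrocyclodeca[b]furan-4-yl (2Z)-2-methylbut-2-enoate | C=C1C(=O)O[C@H]2/C=C(/C)C(=O)CC[C@](C)(O[Si](CC)(CC)CC)C[C@@H](OC(=O)/C(C)=C\C)[C@@H]12 | intermediate
32 | (3aR,4R,6S,9S,10Z,11aS)-9-hydroxy-6,10-dimethyl-3-methylidene-2-oxo-6-[(triethylsilyl)oxy]-2,3,3a,4,5,6,7,8,9,11a-decahydrocyclodeca[b]furan-4-yl (2Z)-2-methylbut-2-enoate | C=C1C(=O)O[C@H]2/C=C(/C)[C@@H](O)CC[C@](C)(O[Si](CC)(CC)CC)C[C@@H](OC(=O)/C(C)=C\C)[C@@H]12 | intermediate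
33 | (3aR,4R,6S,9S,10Z,11aS)-6,9-dihydroxy-6,10-dimethyl-3-methylidene-2-oxo-2,3,3a,4,5,6,7,8,9,11a-decahydrocyclodeca[b]furan-4-yl (2Z)-2-methylbut-2-enoate | C=C1C(=O)O[C@H]2/C=C(/C)[C@@H](O)CC[C@](C)(O)C[C@@H](OC(=O)/C(C)=C\C)[C@@H]12 | target

**Step count and risks**
Total steps: 22. Longest linear sequence: 19 steps (steps 1–11 and 15–22, from geraniol).

Most likely to fail, first: step 15. The syn (cis-lactone) outcome follows from the Z-bromide, but the facial sense relative to C8 rests on a steric and stereoelectronic model, not on a reagent. Fallback: from bromide 15, Pd-catalysed borylation (B2pin2, Pd2(dba)3, DMSO, 50 °C) gives methyl (2E,4R,6S)-4-[(4-methoxybenzyl)oxy]-6,10-dimethyl-2-[(4,4,5,5-tetramethyl-1,3,2-dioxaborolan-2-yl)methyl]-6-[(triethylsilyl)oxy]undeca-2,9-dienoate F1. Allylboration of 19 with F1 under (R)-TRIP phosphoric acid catalysis (toluene, −30 to 0 °C) lets the catalyst choose the aldehyde face while the unchanged alkene geometry still enforces the syn relationship. Aqueous work-up gives hydroxy ester 21, where the route is rejoined at the PPTS lactonisation of step 15.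

Second: step 19. Closing a strained ten-membered ring competes with oligomerisation and proto-deiodination. Fallback: from aldehyde 28, Pinnick oxidation (NaClO2, NaH2PO4, 2-methylbut-2-ene) gives the carboxylic acid F2. Stannylation (Me3SnSnMe3, Pd(PPh3)4, PhMe, 80 °C) gives the alkenylstannane acid F3. 1-Chloro-N,N,2-trimethylprop-1-en-1-amine converts it to the acid chloride F4, and intramolecular Stille acylation (Pd2(dba)3, tri(2-furyl)phosphine, THF, high dilution) gives enone 31 directly, skipping 30 and step 20.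

Third: step 10. The Morita–Baylis–Hillman reaction is slow on a hindered α-alkoxy aldehyde, and long exposure to DABCO risks C8 epimerisation. Fallback: from aldehyde 12, vinylalumination; methyl propiolate with iBu2AlH and N-methylmorpholine N-oxide (THF, 0 °C) generates the α-(methoxycarbonyl)vinylalane, which adds to 12 within hours and gives 14 after work-up. This detour makes no compound outside the list (none F0).

**Further compounds**
F1 | step 15 | methyl (2E,4R,6S)-4-[(4-methoxybenzyl)oxy]-6,10-dimethyl-2-[(4,4,5,5-tetramethyl-1,3,2-dioxaborolan-2-yl)methyl]-6-[(triethylsilyl)oxy]undeca-2,9-dienoate | CC(C)=CCC[C@](C)(O[Si](CC)(CC)CC)C[C@@H](OCc1ccc(OC)cc1)/C=C(\CB1OC(C)(C)C(C)(C)O1)C(=O)OC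
F2 | step 19 | (4S,6R)-6-[(2R,3R)-2-[(1Z)-2-iodoprop-1-en-1-yl]-4-methylidene-5-oxooxolan-3-yl]-4-methyl-6-{[(2Z)-2-methylbut-2-enoyl]oxy}-4-[(triethylsilyl)oxy]hexanoic acid (carboxylic acid from 28) | C=C1C(=O)O[C@@H](/C=C(/C)I)[C@H]1[C@H](OC(=O)/C(C)=C\C)C[C@@](C)(O[Si](CC)(CC)CC)CCC(=O)O
F3 | step 19 | trimethylstannyl analogue of F2 (SnMe3 in place of I, same alkene geometry) | C=C1C(=O)O[C@@H](/C=C(/C)[Sn](C)(C)C)[C@H]1[C@H](OC(=O)/C(C)=C\C)C[C@@](C)(O[Si](CC)(CC)CC)CCC(=O)O
F4 | step 19 | acid chloride of F3 | C=C1C(=O)O[C@@H](/C=C(/C)[Sn](C)(C)C)[C@H]1[C@H](OC(=O)/C(C)=C\C)C[C@@](C)(O[Si](CC)(CC)CC)CCC(=O)Cl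
F0 | step 10 | none | none
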